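A direct plan would carry a protected 4-bromo-3-hydroxybenzyl alcohol through enolate arylation, α-methylenation and ester reduction to a 2-arylallyl alcohol, put both ring esters on it to reach A1, epoxidise A1 with Ti(OiPr)4/tartrate/t-BuOOH to the epoxy alcohol A2 and acetylate last; the (R)-acid would be made by way of the N-butanoyl oxazolidinone A3.
Its weakest step would be the hydroxyl-directed asymmetric epoxidation of A1: 2-aryl (1,1-disubstituted) allylic alcohols are a poor class for this catalyst in enantioselectivity, the tertiary benzylic epoxy alcohol A2 is opened under titanium alkoxide, and Ti(OiPr)4 can move the neighbouring aryl ester onto the free hydroxyl, all on the most advanced material.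
The second would be the shuttle of three mutually orthogonal protecting groups over the phenolic, benzylic and allylic oxygens, about seven operations that form no bond of the target.
The third would be the three-step auxiliary sequence (acylation, methylation, peroxide cleavage) spent on a five-carbon acid with one stereocentre that can be bought.

Plan of the new route (thymol numbering: C7 benzylic CH2, C8 quaternary oxirane carbon, C9 oxirane CH2, C10 acetoxymethyl carbon).
C8 carries two CH2–O arms, C9 and C10, that differ only in what their oxygen is tied to. With the oxirane opened and the acetate removed they are the diastereotopic CH2OH groups of a 2-arylpropane-1,2,3-triol, and a lipase can break this latent local mirror plane through C8.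
Cuts, in retrosynthetic order: the O–C9 bond of the oxirane (3-exo closure, last step); the acetyl–O10 bond (lipase, which sets C8 and puts on the acetate of the target in one act); the angeloyl–O(aryl) and 2-methylbutanoyl–O7 bonds; the aryl–C8 bond (ortho-lithiated phenoxide plus the acetonide of dihydroxyacetone).
The benzene ring is bought with its 1,2,4-pattern, and the oxirane is the last ring to form, after (not before) all three acyl groups are in place.
No alkene is epoxidised and no titanium meets the aryl ester; the only protecting group is the acetonide that the C3 ketone brings along; (R)-2-methylbutanoic acid is bought and never activated.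

Key step: step 5

Assumption: which diastereotopic arm a given lipase acetylates in this new triol is empirical; the route is written for a lipase found by screening (Burkholderia cepacia, Pseudomonas fluorescens, Candida antarctica B) that acetylates the pro-R arm, and the fallback to step 5 supplies the opposite sense.

Step 1
Reactants: 1 2-bromo-5-(hydroxymethyl)phenol; 2 2,2-dimethyl-1,3-dioxan-5-one
Product: 4 5-[2-hydroxy-4-(hydroxymethyl)phenyl]-2,2-dimethyl-1,3-dioxan-5-ol, via trilithio species 3 (not isolated)
Conditions: n-BuLi (2.0 equiv), THF, −78 → 0 °C; t-BuLi (2.1 equiv), −78 °C; then 2 (1.2 equiv), −78 → −20 °C; aq. NH4Cl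
Reagents that add atoms: none
Why: Bromine–lithium exchange on the dilithium salt of the bromophenol gives an ortho-lithiated phenoxide whose 1,2-addition to the ketone joins the arene to C8 and brings in both CH2O arms as the acetonide, with no stereocentre formed because the two arms are identical.

Step 2
Reactants: 4 5-[2-hydroxy-4-(hydroxymethyl)phenyl]-2,2-dimethyl-1,3-dioxan-5-ol; 5 (R)-2-methylbutanoic acid
Product: 6 3-hydroxy-4-(5-hydroxy-2,2-dimethyl-1,3-dioxan-5-yl)benzyl (R)-2-methylbutanoate
Conditions: 5 (1.2 equiv), PPh3, DIAD, THF, 0 °C → rt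
Reagents that add atoms: none
Why: Mitsunobu esterification, in which the carboxylic acid (about five pKa units more acidic than the hindered phenol) protonates the betaine and displaces the primary benzylic oxyphosphonium ion, the tertiary alcohol is not activated, and the acid acts only as a nucleophile so its α-stereocentre cannot epimerise.

Step 3
Reactants: 6 3-hydroxy-4-(5-hydroxy-2,2-dimethyl-1,3-dioxan-5-yl)benzyl (R)-2-methylbutanoate; 7 angelic acid [(Z)-2-methylbut-2-enoic acid]
Product: 10 2-(5-hydroxy-2,2-dimethyl-1,3-dioxan-5-yl)-5-{[(R)-2-methylbutanoyl]oxymethyl}phenyl (Z)-2-methylbut-2-enoate, via angelic anhydride 8 (not isolated), via lithium phenoxide 9 (not isolated)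
Conditions: 7 (2.4 equiv), DCC (1.2 equiv), CH2Cl2, 0 °C → rt, filter; 6, LiN(SiMe3)2 (1.0 equiv), THF, −78 °C; then the anhydride solution, −78 → 0 °C; aq. NH4Cl
Reagents that add atoms: none
Why: O-acylation of a stoichiometrically formed phenoxide by the symmetric anhydride should acylate only the phenol (the tertiary alcohol stays protonated), and the absence of nucleophilic catalyst, chloride and excess base closes the addition–elimination path from angelate to tiglate.

Step 4
Reactants: 10 2-(5-hydroxy-2,2-dimethyl-1,3-dioxan-5-yl)-5-{[(R)-2-methylbutanoyl]oxymethyl}phenyl (Z)-2-methylbut-2-enoate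
Product: 11 2-(1,2,3-trihydroxypropan-2-yl)-5-{[(R)-2-methylbutanoyl]oxymethyl}phenyl (Z)-2-methylbut-2-enoate
Conditions: 1 M aq. HCl/THF (1:3), rt; used without storage
Reagents that add atoms: none
Why: Acid-catalysed ketal hydrolysis frees the two primary hydroxyls at room temperature without harm to the aryl enoate, the benzylic ester or the electron-poor tertiary benzylic alcohol, and mineral acid is used instead of acetic acid so that no epimeric monoacetates can form.

Step 5
Reactants: 11 2-(1,2,3-trihydroxypropan-2-yl)-5-{[(R)-2-methylbutanoyl]oxymethyl}phenyl (Z)-2-methylbut-2-enoate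
Product: 12 2-[(2R)-1-acetoxy-2,3-dihydroxypropan-2-yl]-5-{[(R)-2-methylbutanoyl]oxymethyl}phenyl (Z)-2-methylbut-2-enoate
Conditions: immobilised lipase (serine hydrolase) from Burkholderia cepacia, vinyl acetate (5 equiv), t-BuOMe, 25 °C, run until 11 is consumed; filter off the enzyme
Reagents that add atoms: vinyl acetate, C=COC(C)=O
Why: The active-site serine of the lipase is acetylated by vinyl acetate (the vinyl alcohol released tautomerises to acetaldehyde, so the transfer is irreversible), and the acetyl enzyme hands the acetyl group to the one primary hydroxyl of the bound triol that lies at the catalytic histidine, required here to be the pro-R arm. The closest known reaction type is the lipase-catalysed enantiotopos-selective acylation of prochiral 2-substituted propane-1,3-diols and 2-substituted glycerols with vinyl esters. No ring closes in this step; it decides which arm keeps the acetate of the target (C10) and which is left free to become the oxirane CH2 (C9). The new stereocentre C8 is set by the enzyme alone, since the substrate has no bias, and slow further acetylation to the diacetate should consume the minor monoacetate faster and so raise the diastereomeric purity at some cost in yield. Chemoselectivity rests on the substrate: lipases do not accept the tertiary hydroxyl, no phenolic or benzylic hydroxyl is free, and the α-branched benzylic ester and the hindered aryl (Z)-enoate are poor acyl donors for the enzyme. The neutral aprotic medium keeps acetyl migration between the arms, which would epimerise 12, slow.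

Step 6
Reactants: 12 2-[(2R)-1-acetoxy-2,3-dihydroxypropan-2-yl]-5-{[(R)-2-methylbutanoyl]oxymethyl}phenyl (Z)-2-methylbut-2-enoate
Product: 14 2-[(2R)-2-(acetoxymethyl)oxiran-2-yl]-5-{[(R)-2-methylbutanoyl]oxymethyl}phenyl (Z)-2-methylbut-2-enoate, via primary mesylate 13 (not isolated)
Conditions: MsCl (1.05 equiv), Et3N (1.5 equiv), CH2Cl2, −20 °C; then DBU (2 equiv), −20 °C → rt
Reagents that add atoms: none
Why: Sulfene-type mesylation takes the only primary hydroxyl faster than base can shift the acetyl group between the arms, and the amidine base then triggers 3-exo-tet intramolecular Williamson closure of the tertiary hydroxyl onto C9 (the way glycidyl esters are made from 1-acyl-3-sulfonyl glycerols), which breaks no bond at C8, so the configuration set by the enzyme is kept (the descriptor reads R in 12 and 14 and S in 13 only because the CIP ranks of the arms change).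

**Compound list**
1 | 2-bromo-5-(hydroxymethyl)phenol | OCc1ccc(Br)c(O)c1 | starting material
2 | 2,2-dimethyl-1,3-dioxan-5-one | CC1(C)OCC(=O)CO1 | starting material
3 | lithium 2-lithio-5-[(lithiooxy)methyl]phenolate (formed in the flask) | [Li]OCc1ccc([Li])c(O[Li])c1 | intermediate
4 | 5-[2-hydroxy-4-(hydroxymethyl)phenyl]-2,2-dimethyl-1,3-dioxan-5-ol | CC1(C)OCC(O)(CO1)c1ccc(CO)cc1O | intermediate
5 | (R)-2-methylbutanoic acid | CC[C@@H](C)C(=O)O | starting material
6 | 3-hydroxy-4-(5-hydroxy-2,2-dimethyl-1,3-dioxan-5-yl)benzyl (R)-2-methylbutanoate | CC1(C)OCC(O)(CO1)c1ccc(COC(=O)[C@H](C)CC)cc1O | intermediate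
7 | angelic acid, (Z)-2-methylbut-2-enoic acid | C/C=C(/C)C(=O)O | starting material
8 | angelic anhydride, (Z)-2-methylbut-2-enoic anhydride (formed in the flask) | C/C=C(/C)C(=O)OC(=O)C(/C)=C\C | intermediate
9 | lithium phenoxide of 6 (formed in the flask) | CC1(C)OCC(O)(CO1)c1ccc(COC(=O)[C@H](C)CC)cc1[O-].[Li+] | intermediate
10 | 2-(5-hydroxy-2,2-dimethyl-1,3-dioxan-5-yl)-5-{[(R)-2-methylbutanoyl]oxymethyl}phenyl (Z)-2-methylbut-2-enoate | C/C=C(/C)C(=O)Oc1cc(COC(=O)[C@H](C)CC)ccc1C1(O)COC(C)(C)OC1 | intermediate
11 | 2-(1,2,3-trihydroxypropan-2-yl)-5-{[(R)-2-methylbutanoyl]oxymethyl}phenyl (Z)-2-methylbut-2-enoate | C/C=C(/C)C(=O)Oc1cc(COC(=O)[C@H](C)CC)ccc1C(O)(CO)CO | intermediate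
12 | 2-[(2R)-1-acetoxy-2,3-dihydroxypropan-2-yl]-5-{[(R)-2-methylbutanoyl]oxymethyl}phenyl (Z)-2-methylbut-2-enoate | C/C=C(/C)C(=O)Oc1cc(COC(=O)[C@H](C)CC)ccc1[C@](O)(COC(C)=O)CO | intermediate
13 | 2-[(2S)-1-acetoxy-2-hydroxy-3-(methylsulfonyloxy)propan-2-yl]-5-{[(R)-2-methylbutanoyl]oxymethyl}phenyl (Z)-2-methylbut-2-enoate (formed in the flask) | C/C=C(/C)C(=O)Oc1cc(COC(=O)[C@H](C)CC)ccc1[C@](O)(COC(C)=O)COS(C)(=O)=O | intermediate
14 | 2-[(2R)-2-(acetoxymethyl)oxiran-2-yl]-5-{[(R)-2-methylbutanoyl]oxymethyl}phenyl (Z)-2-methylbut-2-enoate (CNP0256757.1) | C/C=C(/C)C(=O)Oc1cc(COC(=O)[C@H](C)CC)ccc1[C@]1(COC(C)=O)CO1 | target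

Total step count: 6. Longest linear sequence: 6 steps (1 → 4 → 6 → 10 → 11 → 12 → 14).

Steps most likely to fail:

Step 5. The lipase may discriminate the two arms poorly, or prefer the pro-S arm, because the ortho-acyloxyaryl group is new to the enzyme; over-acetylation may also cut into the yield. The fallback runs the enzyme in the hydrolytic mode. It sets out from 11, which with Ac2O and pyridine in CH2Cl2 at 0 °C should give 2-(1,3-diacetoxy-2-hydroxypropan-2-yl)-5-{[(R)-2-methylbutanoyl]oxymethyl}phenyl (Z)-2-methylbut-2-enoate F1, the tertiary hydroxyl staying free. A lipase that prefers the pro-S arm would then remove the pro-S acetate of F1 in t-BuOMe over aq. NaH2PO4/Na2HPO4 buffer (pH 7), which leaves the pro-R arm acetylated and comes back to the route at 12.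

Step 6. Once the tertiary hydroxyl is deprotonated, the angeloyl group may shift from the phenolic oxygen to the alkoxide through a six-membered transition state, and the phenoxide so formed would then alkylate at C9 to a dihydrobenzofuran; an acetyl shift followed by four-membered ring closure is a lesser drain. The fallback avoids both sulfonate and free alkoxide. It sets out from 12, which is added to the preformed PPh3/DIAD betaine in toluene at 0 °C and warmed to 50 °C (Mitsunobu-type cyclodehydration of a 1,2-diol). The primary oxygen is activated on phosphorus through 2-[(4S)-4-(acetoxymethyl)-2,2,2-triphenyl-1,3,2λ5-dioxaphospholan-4-yl]-5-{[(R)-2-methylbutanoyl]oxymethyl}phenyl (Z)-2-methylbut-2-enoate F2, which should collapse by loss of triphenylphosphine oxide, with the tertiary oxygen closing onto C9, and come back to the route at 14.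

Step 1. The trianion may aggregate or dissolve poorly, and the aryllithium may enolise the ketone instead of adding to it. The fallback masks both acidic hydroxyls and adds two steps. It sets out from 1, which with TBSCl and imidazole in DMF should give [4-bromo-3-(tert-butyldimethylsilyloxy)benzyl]oxy(tert-butyl)dimethylsilane F3. Exchange with n-BuLi in THF at −78 °C gives the soluble monolithium compound {2-(tert-butyldimethylsilyloxy)-4-[(tert-butyldimethylsilyloxy)methyl]phenyl}lithium F4, which is trapped at once at −78 °C with 2, before a 1,3 oxygen-to-carbon silyl shift can set in. The adduct 5-{2-(tert-butyldimethylsilyloxy)-4-[(tert-butyldimethylsilyloxy)methyl]phenyl}-2,2-dimethyl-1,3-dioxan-5-ol F5 is desilylated with Bu4NF in THF and comes back to the route at 4.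

Further compounds
F1 | step 5 | 2-(1,3-diacetoxy-2-hydroxypropan-2-yl)-5-{[(R)-2-methylbutanoyl]oxymethyl}phenyl (Z)-2-methylbut-2-enoate | C/C=C(/C)C(=O)Oc1cc(COC(=O)[C@H](C)CC)ccc1C(O)(COC(C)=O)COC(C)=O
F2 | step 6 | 2-[(4S)-4-(acetoxymethyl)-2,2,2-triphenyl-1,3,2λ5-dioxaphospholan-4-yl]-5-{[(R)-2-methylbutanoyl]oxymethyl}phenyl (Z)-2-methylbut-2-enoate | C/C=C(/C)C(=O)Oc1cc(COC(=O)[C@H](C)CC)ccc1[C@]1(COC(C)=O)COP(c2ccccc2)(c2ccccc2)(c2ccccc2)O1
F3 | step 1 | [4-bromo-3-(tert-butyldimethylsilyloxy)benzyl]oxy(tert-butyl)dimethylsilane | CC(C)(C)[Si](C)(C)OCc1ccc(Br)c(O[Si](C)(C)C(C)(C)C)c1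
F4 | step 1 | {2-(tert-butyldimethylsilyloxy)-4-[(tert-butyldimethylsilyloxy)methyl]phenyl}lithium | CC(C)(C)[Si](C)(C)OCc1ccc([Li])c(O[Si](C)(C)C(C)(C)C)c1
F5 | step 1 | 5-{2-(tert-butyldimethylsilyloxy)-4-[(tert-butyldimethylsilyloxy)methyl]phenyl}-2,2-dimethyl-1,3-dioxan-5-ol | CC1(C)OCC(O)(CO1)c1ccc(CO[Si](C)(C)C(C)(C)C)cc1O[Si](C)(C)C(C)(C)C
A1 | direct plan | 2-(3-hydroxyprop-1-en-2-yl)-5-{[(R)-2-methylbutanoyl]oxymethyl}phenyl (Z)-2-methylbut-2-enoate | C/C=C(/C)C(=O)Oc1cc(COC(=O)[C@H](C)CC)ccc1C(=C)CO
A2 | direct plan | 2-[(S)-2-(hydroxymethyl)oxiran-2-yl]-5-{[(R)-2-methylbutanoyl]oxymethyl}phenyl (Z)-2-methylbut-2-enoate | C/C=C(/C)C(=O)Oc1cc(COC(=O)[C@H](C)CC)ccc1[C@]1(CO)CO1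
A3 | direct plan | (R)-4-benzyl-3-butanoyl-1,3-oxazolidin-2-one | CCCC(=O)N1[C@H](Cc2ccccc2)COC1=O
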